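Ring A and ring B are forged in one thermal event: an intramolecular Diels–Alder reaction of a 2-pyranone with a tethered terminal alkyne, followed by loss of CO2. The feature exploited is ring A itself: C6–OMe and C7–OH flanked by unsubstituted C5 and C8 map onto a 4-methoxy-3-acyloxy-2-pyranone plus a terminal alkyne, and C4, C3, C2, C1 of ring B form the four-carbon tether, so C7–C8 and C4a–C8a are made together. The precursor is an E-dienal: pyranone on C4, formyl group on C3, and the preset C2 (acetal) and C1 (aryl, ethynyl) stereocentres.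

Key step: step 11

Remark (assumption on the chemistry): the target is made as the open γ-hydroxy aldehyde drawn; ring–chain equilibration of the C2 formyl group with the C3 hydroxymethyl group (five-membered lactol) is possible and is treated as the same compound.

Remark (descriptors): locants C1–C8a are those of the dihydronaphthalene. In the acyclic cycloaddition substrate the alkene that holds the pyranone cis to the C2 carbon is E by the sequence rules, and the aryl-bearing carbon is R (aryl > ethynyl > alkyl). It reads 1S in the bicyclic product only because C8a then outranks the aryl group. C2 reads S while its third carbon substituent is a CH2 group and R once that carbon is sp2. Neither change reflects a change in space.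

Remark (pyranone): commercial 4-oxygenated 6-methyl-2-pyranones carry no oxygen on C3, so that oxygen is installed explicitly in steps 6 and 7.

**Route**

Step 1
Reactants: 1 vanillin
Product: 2 4-[(tert-butyldimethylsilyl)oxy]-3-methoxybenzaldehyde
Conditions: TBSCl, imidazole, DMF, rt
Reagents that add atoms: tert-butyldimethylsilyl chloride, CC(C)(C)[Si](C)(C)Cl
Why: Imidazole-assisted O-silylation masks the acidic phenol before the Grignard step and forms no stereocentre.

Step 2
Reactants: 2 4-[(tert-butyldimethylsilyl)oxy]-3-methoxybenzaldehyde; 3 ethynylmagnesium bromide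
Product: 5 rac-1-{4-[(tert-butyldimethylsilyl)oxy]-3-methoxyphenyl}prop-2-yn-1-yl acetate, via bromomagnesium propargylic alkoxide 4 (not isolated)
Conditions: HC≡CMgBr, THF, −78 to 0 °C; then Ac2O, 0 °C to rt
Reagents that add atoms: acetic anhydride, CC(=O)OC(C)=O
Why: Grignard 1,2-addition to the aldehyde and in situ O-acylation of the magnesium alkoxide give the terminal propargylic ester, left racemic on purpose because this centre is ionised and reset in step 3.

Step 3
Reactants: 5 rac-1-{4-[(tert-butyldimethylsilyl)oxy]-3-methoxyphenyl}prop-2-yn-1-yl acetate; 6 pent-4-enal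
Product: 7 (2S,3R)-3-{4-[(tert-butyldimethylsilyl)oxy]-3-methoxyphenyl}-2-(prop-2-en-1-yl)pent-4-ynal
Conditions: (CuOTf)2·C6H6 (5 mol %), single-enantiomer Me-pybox (10 mol %), (R)-α,α-diphenylprolinol trimethylsilyl ether (20 mol %), i-Pr2NEt, THF, −20 °C
Reagents that add atoms: none
Why: In this cooperative copper/enamine propargylic substitution the chiral pybox–copper allenylidene formed from either enantiomer of 5 fixes the propargylic carbon (3R, future C1; the ligand antipode is chosen for this sense) while the enamine of 6 reacts through the face left open by the diarylprolinol silyl ether to fix the α-carbon (2S, future C2), the minor diastereomer being removed by chromatography.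

Step 4
Reactants: 7 (2S,3R)-3-{4-[(tert-butyldimethylsilyl)oxy]-3-methoxyphenyl}-2-(prop-2-en-1-yl)pent-4-ynal
Product: 8 (4S,5R)-5-{4-[(tert-butyldimethylsilyl)oxy]-3-methoxyphenyl}-4-(dimethoxymethyl)hept-1-en-6-yne
Conditions: HC(OMe)3, PPTS (cat.), MeOH, rt
Reagents that add atoms: trimethyl orthoformate, COC(OC)OC
Why: Acid-catalysed acetalisation with orthoformate as water scavenger locks the epimerisable α-branched aldehyde at once under conditions too mild to enolise C2 or to touch the aryl silyl ether, alkene or alkyne.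

Step 5
Reactants: 8 (4S,5R)-5-{4-[(tert-butyldimethylsilyl)oxy]-3-methoxyphenyl}-4-(dimethoxymethyl)hept-1-en-6-yne
Product: 9 (3S,4R)-4-{4-[(tert-butyldimethylsilyl)oxy]-3-methoxyphenyl}-3-(dimethoxymethyl)hex-5-ynal
Conditions: OsO4 (2 mol %), NaIO4, 2,6-lutidine, dioxane–H2O (3:1), rt
Reagents that add atoms: osmium tetroxide, O=[Os](=O)(=O)=O (catalytic oxygen carrier); sodium periodate, [Na+].[O-]I(=O)(=O)=O
Why: In this Lemieux–Johnson cleavage OsO4 dihydroxylates the terminal alkene much faster than the alkyne or the arene and periodate cleaves the diol, the lutidine buffer sparing the acetal, so the C3 methylene aldehyde appears without touching either stereocentre.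

Step 6
Reactants: 10 4-methoxy-6-methyl-2H-pyran-2-one
Product: 11 3-bromo-4-methoxy-6-methyl-2H-pyran-2-one
Conditions: NBS, MeCN, rt, dark
Reagents that add atoms: N-bromosuccinimide, O=C1CCC(=O)N1Br
Why: Electrophilic bromination occurs at C3, the most nucleophilic ring carbon because it is the β-carbon of the 4-methoxy enol ether.

Step 7
Reactants: 11 3-bromo-4-methoxy-6-methyl-2H-pyran-2-one
Product: 13 3-hydroxy-4-methoxy-6-methyl-2H-pyran-2-one, via 3-boryl pyranone 12 (not isolated)
Conditions: B2pin2, Pd(dppf)Cl2 (3 mol %), KOAc, dioxane, 85 °C; then NaBO3·4H2O, THF–H2O, rt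
Reagents that add atoms: sodium perborate, [Na+].[O-]OB=O; bis(pinacolato)diboron, CC1(C)OB(OC1(C)C)B1OC(C)(C)C(C)(C)O1 (its boron stays only in 12)
Why: Miyaura borylation of the vinylic bromide followed by oxidative C–B to C–O cleavage installs the C3 oxygen with an acetate base and a mild peroxide that the lactone tolerates.

Step 8
Reactants: 13 3-hydroxy-4-methoxy-6-methyl-2H-pyran-2-one
Product: 14 4-methoxy-6-methyl-2-oxo-2H-pyran-3-yl 2,2-dimethylpropanoate
Conditions: PivCl, Et3N, DMAP (cat.), CH2Cl2, 0 °C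
Reagents that add atoms: pivaloyl chloride, CC(C)(C)C(Cl)=O
Why: O-acylation of the acidic enol gives a pivalate that survives SeO2, amine catalysis and 180 °C better than a silyl ether would, and as a weaker donor it keeps the pyranone LUMO low for the key step.

Step 9
Reactants: 14 4-methoxy-6-methyl-2-oxo-2H-pyran-3-yl 2,2-dimethylpropanoate
Product: 15 6-formyl-4-methoxy-2-oxo-2H-pyran-3-yl 2,2-dimethylpropanoate
Conditions: SeO2, 1,4-dioxane, 150 °C, sealed tube
Reagents that add atoms: selenium dioxide, O=[Se]=O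
Why: Riley oxidation converts the vinylogously activated 6-methyl group into the aldehyde, the only C–H position in 14 that SeO2 can attack.

Step 10
Reactants: 9 (3S,4R)-4-{4-[(tert-butyldimethylsilyl)oxy]-3-methoxyphenyl}-3-(dimethoxymethyl)hex-5-ynal; 15 6-formyl-4-methoxy-2-oxo-2H-pyran-3-yl 2,2-dimethylpropanoate
Product: 16 6-[(1E,3R,4R)-4-{4-[(tert-butyldimethylsilyl)oxy]-3-methoxyphenyl}-3-(dimethoxymethyl)-2-formylhex-1-en-5-yn-1-yl]-4-methoxy-2-oxo-2H-pyran-3-yl 2,2-dimethylpropanoate
Conditions: pyrrolidine (20 mol %), PhCO2H (20 mol %), 4 Å MS, CH2Cl2, rt; 15 in slight excess, 9 added slowly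
Reagents that add atoms: none
Why: In this amine-catalysed crossed aldol condensation the enamine of 9 adds to the non-enolisable, highly electrophilic aldehyde 15 and elimination gives the thermodynamically preferred E-enal (pyranone trans to CHO, hence cis to the C2 carbon), while C2 sits β to the reacting aldehyde and cannot epimerise.

Step 11
Reactants: 16 6-[(1E,3R,4R)-4-{4-[(tert-butyldimethylsilyl)oxy]-3-methoxyphenyl}-3-(dimethoxymethyl)-2-formylhex-1-en-5-yn-1-yl]-4-methoxy-2-oxo-2H-pyran-3-yl 2,2-dimethylpropanoate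
Product: 18 (1S,2R)-1-{4-[(tert-butyldimethylsilyl)oxy]-3-methoxyphenyl}-2-(dimethoxymethyl)-3-formyl-6-methoxy-1,2-dihydronaphthalen-7-yl 2,2-dimethylpropanoate, via bridged bicyclic lactone 17 (not isolated)
Conditions: o-C6H4Cl2 (0.005 M), BHT (10 mol %), 180 °C, sealed tube, Ar, base-washed glass
Reagents that add atoms: none
Why: The pyranone diene adds through its carbons 3 and 6 across the tethered terminal alkyne in a thermal intramolecular [4+2] cycloaddition to give the 2-oxabicyclo[2.2.2]octadienone 17, which loses CO2 by retro-[4+2] and so aromatises ring A; the closest known reaction type is the intramolecular Diels–Alder/decarboxylation of 2-pyranones carrying tethered alkynes. Ring A closes as the six-membered ring of the cycloaddition itself (bonds C7–C8 and C4a–C8a), and ring B closes in the same event as the six-membered tether ring made of C4a, C4, C3, C2, C1 and C8a. No stereocentre is created: C1 and C2 are spectators and the two bridgehead centres of 17 vanish with CO2, so attack on either pyranone face converges on 18. The selectivity needed is regiochemical (OMe on C6, acyloxy on C7, H on C8) and the tether enforces it, because the chain sits on pyranone carbon 6, so the internal alkyne carbon must bond there and the CH terminus to carbon 3. The E alkene holds the pyranone cis to C2, the conjugated formyl and the acyloxy group lower the pyranone LUMO towards the alkyne HOMO, and the neutral medium leaves the acetal, the silyl ether and C2 untouched.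

Step 12
Reactants: 18 (1S,2R)-1-{4-[(tert-butyldimethylsilyl)oxy]-3-methoxyphenyl}-2-(dimethoxymethyl)-3-formyl-6-methoxy-1,2-dihydronaphthalen-7-yl 2,2-dimethylpropanoate
Product: 20 (1S,2R)-2-(dimethoxymethyl)-1-(4-hydroxy-3-methoxyphenyl)-3-(hydroxymethyl)-6-methoxy-1,2-dihydronaphthalen-7-ol, via allylic alcohol 19 (not isolated)
Conditions: NaBH4, MeOH–THF, −20 °C; then NaOMe, 0 °C to rt; aq. NH4Cl
Reagents that add atoms: none
Why: Hydride 1,2-reduction of the conjugated aldehyde (no pyranone is left to compete) is followed in the same pot by methoxide cleavage of the aryl pivalate and aryl silyl ether, and C2 cannot epimerise under this base because it is still an acetal.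

Step 13
Reactants: 20 (1S,2R)-2-(dimethoxymethyl)-1-(4-hydroxy-3-methoxyphenyl)-3-(hydroxymethyl)-6-methoxy-1,2-dihydronaphthalen-7-ol
Product: 21 (1S,2R)-7-hydroxy-1-(4-hydroxy-3-methoxyphenyl)-3-(hydroxymethyl)-6-methoxy-1,2-dihydronaphthalene-2-carbaldehyde
Conditions: PPTS, acetone–H2O (9:1), 30 °C
Reagents that add atoms: water, O
Why: Mild aqueous acid hydrolysis of the dimethyl acetal releases the C2 aldehyde without any base, so the trans C1/C2 relationship, which is also the thermodynamically preferred one, should be retained and the C3=C4 bond should stay in place.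

**Compound list**

1 | vanillin (4-hydroxy-3-methoxybenzaldehyde) | COc1cc(C=O)ccc1O | starting material
2 | 4-[(tert-butyldimethylsilyl)oxy]-3-methoxybenzaldehyde | COc1cc(C=O)ccc1O[Si](C)(C)C(C)(C)C | intermediate
3 | ethynylmagnesium bromide | C#C[Mg]Br | starting material
4 | bromomagnesium 1-{4-[(tert-butyldimethylsilyl)oxy]-3-methoxyphenyl}prop-2-yn-1-olate (racemic) | C#CC(O[Mg]Br)c1ccc(O[Si](C)(C)C(C)(C)C)c(OC)c1 | intermediate (not isolated)
5 | rac-1-{4-[(tert-butyldimethylsilyl)oxy]-3-methoxyphenyl}prop-2-yn-1-yl acetate | CC(=O)OC(C#C)c1ccc(O[Si](C)(C)C(C)(C)C)c(OC)c1 | intermediate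
6 | pent-4-enal | C=CCCC=O | starting material
7 | (2S,3R)-3-{4-[(tert-butyldimethylsilyl)oxy]-3-methoxyphenyl}-2-(prop-2-en-1-yl)pent-4-ynal | O=C[C@@H](CC=C)[C@H](C#C)c1ccc(O[Si](C)(C)C(C)(C)C)c(OC)c1 | intermediate
8 | (4S,5R)-5-{4-[(tert-butyldimethylsilyl)oxy]-3-methoxyphenyl}-4-(dimethoxymethyl)hept-1-en-6-yne | C=CC[C@H](C(OC)OC)[C@H](C#C)c1ccc(O[Si](C)(C)C(C)(C)C)c(OC)c1 | intermediate
9 | (3S,4R)-4-{4-[(tert-butyldimethylsilyl)oxy]-3-methoxyphenyl}-3-(dimethoxymethyl)hex-5-ynal | O=CC[C@H](C(OC)OC)[C@H](C#C)c1ccc(O[Si](C)(C)C(C)(C)C)c(OC)c1 | intermediate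
10 | 4-methoxy-6-methyl-2H-pyran-2-one | CC1=CC(OC)=CC(=O)O1 | starting material
11 | 3-bromo-4-methoxy-6-methyl-2H-pyran-2-one | CC1=CC(OC)=C(Br)C(=O)O1 | intermediate
12 | 4-methoxy-6-methyl-3-(4,4,5,5-tetramethyl-1,3,2-dioxaborolan-2-yl)-2H-pyran-2-one | CC1=CC(OC)=C(B2OC(C)(C)C(C)(C)O2)C(=O)O1 | intermediate (not isolated)
13 | 3-hydroxy-4-methoxy-6-methyl-2H-pyran-2-one | CC1=CC(OC)=C(O)C(=O)O1 | intermediate
14 | 4-methoxy-6-methyl-2-oxo-2H-pyran-3-yl 2,2-dimethylpropanoate | CC1=CC(OC)=C(OC(=O)C(C)(C)C)C(=O)O1 | intermediate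
15 | 6-formyl-4-methoxy-2-oxo-2H-pyran-3-yl 2,2-dimethylpropanoate | O=CC1=CC(OC)=C(OC(=O)C(C)(C)C)C(=O)O1 | intermediate
16 | 6-[(1E,3R,4R)-4-{4-[(tert-butyldimethylsilyl)oxy]-3-methoxyphenyl}-3-(dimethoxymethyl)-2-formylhex-1-en-5-yn-1-yl]-4-methoxy-2-oxo-2H-pyran-3-yl 2,2-dimethylpropanoate | O=C/C(=C/C1=CC(OC)=C(OC(=O)C(C)(C)C)C(=O)O1)[C@H](C(OC)OC)[C@H](C#C)c1ccc(O[Si](C)(C)C(C)(C)C)c(OC)c1 | intermediate
17 | 2-oxabicyclo[2.2.2]octa-5,7-dien-3-one cycloadduct of 16 (bridgeheads are pyranone carbons 3 and 6, their configuration left undefined; C1 and C2 as in 16) | O=C1OC23C=C(OC)C1(OC(=O)C(C)(C)C)C=C2[C@H](c4ccc(O[Si](C)(C)C(C)(C)C)c(OC)c4)[C@@H](C(OC)OC)C(C=O)=C3 | intermediate (not isolated)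
18 | (1S,2R)-1-{4-[(tert-butyldimethylsilyl)oxy]-3-methoxyphenyl}-2-(dimethoxymethyl)-3-formyl-6-methoxy-1,2-dihydronaphthalen-7-yl 2,2-dimethylpropanoate | COc1cc([C@H]2c3cc(OC(=O)C(C)(C)C)c(OC)cc3C=C(C=O)[C@@H]2C(OC)OC)ccc1O[Si](C)(C)C(C)(C)C | intermediate
19 | (1S,2R)-1-{4-[(tert-butyldimethylsilyl)oxy]-3-methoxyphenyl}-2-(dimethoxymethyl)-3-(hydroxymethyl)-6-methoxy-1,2-dihydronaphthalen-7-yl 2,2-dimethylpropanoate | COc1cc([C@H]2c3cc(OC(=O)C(C)(C)C)c(OC)cc3C=C(CO)[C@@H]2C(OC)OC)ccc1O[Si](C)(C)C(C)(C)C | intermediate (not isolated)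
20 | (1S,2R)-2-(dimethoxymethyl)-1-(4-hydroxy-3-methoxyphenyl)-3-(hydroxymethyl)-6-methoxy-1,2-dihydronaphthalen-7-ol | COc1cc([C@H]2c3cc(O)c(OC)cc3C=C(CO)[C@@H]2C(OC)OC)ccc1O | intermediate
21 | (1S,2R)-7-hydroxy-1-(4-hydroxy-3-methoxyphenyl)-3-(hydroxymethyl)-6-methoxy-1,2-dihydronaphthalene-2-carbaldehyde | COc1cc([C@H]2c3cc(O)c(OC)cc3C=C(CO)[C@@H]2C=O)ccc1O | target

**Step count and risk**

Total steps: 13. Longest linear sequence: 9 steps (steps 1–5 and 10–13, from vanillin); the pyranone branch (steps 6–9) joins at step 10.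

The three steps most likely to fail:

Step 11. The conjugated dienal may oligomerise, or the acetal may lose methanol, faster than the unactivated terminal alkyne is captured at the temperature it needs. The fallback sets out from 16 and comes back at 20; it moves the cycloaddition onto a reduced, non-conjugated and thermally hardier substrate. Luche reduction of 16 (NaBH4, CeCl3·7H2O, MeOH, −40 °C) should give the allylic alcohol 6-[(1E,3R,4R)-4-aryl-3-(dimethoxymethyl)-2-(hydroxymethyl)hex-1-en-5-yn-1-yl]-4-methoxy-2-oxo-2H-pyran-3-yl pivalate F1. Acylation (PivCl, pyridine, DMAP) gives its allylic pivalate F2. Thermolysis of F2 (o-C6H4Cl2, 200–220 °C, sealed or microwave) passes through the bridged bicyclic lactone F3 (not isolated) to the 3-(pivaloyloxymethyl) dihydronaphthalene F4. NaOMe in MeOH then removes both pivalates and the aryl silyl ether to give 20.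

Step 3. Diastereoselectivity may be eroded by a mismatched catalyst pair or by epimerisation of the α-branched aldehyde through enamine re-formation, and the electron-rich benzylic acetate may undergo racemic background substitution. The fallback sets out from 2 and comes back at 7; it fixes the two centres one at a time by independently controlled, known reactions.
- Knoevenagel condensation of 2 with Meldrum's acid gives the arylidene Meldrum's acid F5.
- Rhodium-catalysed enantioselective conjugate addition of trimethylsilylacetylene (Rh(acac)(C2H4)2, chiral biaryl bisphosphine, aqueous dioxane) gives the (S)-propargylic Meldrum's acid adduct F6.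
- Hydrolytic decarboxylation (wet DMF, 100 °C) gives (3S)-3-aryl-5-(trimethylsilyl)pent-4-ynoic acid F7.
- Mixed-anhydride acylation (PivCl, Et3N; then n-BuLi-lithiated (S)-4-benzyl-1,3-oxazolidin-2-one) gives the imide F8.
- Auxiliary-controlled enolate allylation (NaN(SiMe3)2, allyl iodide, THF, −78 °C) gives the (2S,3S)-allylated imide F9.
- LiBH4 reduction gives (2S,3S)-3-aryl-2-(prop-2-en-1-yl)-5-(trimethylsilyl)pent-4-yn-1-ol F10.
- Alkyne C-desilylation with AgNO3 in aqueous acetone gives (2S,3R)-3-aryl-2-(prop-2-en-1-yl)pent-4-yn-1-ol F11.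
- DMP oxidation gives 7.

Step 10. Self-condensation of 9, conjugate addition or acyl transfer of the amine at the pyranone, or incomplete dehydration may compete. The fallback sets out from 9 (with 15) and comes back at 16; it replaces amine catalysis by a Mukaiyama aldol addition and separate elimination. Silylation of 9 (TMSCl, Et3N, DMF, 80 °C) gives the trimethylsilyl enol ether of 9 F12 (E/Z mixture). BF3·OEt2-promoted addition of F12 to 15 at −78 °C gives the β-hydroxy aldehyde F13 (mixture at the two new centres). MsCl and Et3N convert F13 through its mesylate F14 (not isolated) by E1cB elimination into the E-enal 16.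

Further compounds
F1 | step 11 | 6-[(1E,3R,4R)-4-{4-[(tert-butyldimethylsilyl)oxy]-3-methoxyphenyl}-3-(dimethoxymethyl)-2-(hydroxymethyl)hex-1-en-5-yn-1-yl]-4-methoxy-2-oxo-2H-pyran-3-yl 2,2-dimethylpropanoate | OC/C(=C/C1=CC(OC)=C(OC(=O)C(C)(C)C)C(=O)O1)[C@H](C(OC)OC)[C@H](C#C)c1ccc(O[Si](C)(C)C(C)(C)C)c(OC)c1
F2 | step 11 | allylic pivalate of F1 | CC(C)(C)C(=O)OC/C(=C/C1=CC(OC)=C(OC(=O)C(C)(C)C)C(=O)O1)[C@H](C(OC)OC)[C@H](C#C)c1ccc(O[Si](C)(C)C(C)(C)C)c(OC)c1
F3 | step 11 | bridged bicyclic lactone from F2 (bridgehead configuration undefined) | O=C1OC23C=C(OC)C1(OC(=O)C(C)(C)C)C=C2[C@H](c4ccc(O[Si](C)(C)C(C)(C)C)c(OC)c4)[C@@H](C(OC)OC)C(COC(=O)C(C)(C)C)=C3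
F4 | step 11 | (1S,2R)-1-{4-[(tert-butyldimethylsilyl)oxy]-3-methoxyphenyl}-2-(dimethoxymethyl)-6-methoxy-3-[(pivaloyloxy)methyl]-1,2-dihydronaphthalen-7-yl 2,2-dimethylpropanoate | COc1cc([C@H]2c3cc(OC(=O)C(C)(C)C)c(OC)cc3C=C(COC(=O)C(C)(C)C)[C@@H]2C(OC)OC)ccc1O[Si](C)(C)C(C)(C)C
F5 | step 3 | 5-({4-[(tert-butyldimethylsilyl)oxy]-3-methoxyphenyl}methylidene)-2,2-dimethyl-1,3-dioxane-4,6-dione | COc1cc(C=C2C(=O)OC(C)(C)OC2=O)ccc1O[Si](C)(C)C(C)(C)C
F6 | step 3 | 5-[(1S)-1-{4-[(tert-butyldimethylsilyl)oxy]-3-methoxyphenyl}-3-(trimethylsilyl)prop-2-yn-1-yl]-2,2-dimethyl-1,3-dioxane-4,6-dione | C[Si](C)(C)C#C[C@H](c1ccc(O[Si](C)(C)C(C)(C)C)c(OC)c1)C1C(=O)OC(C)(C)OC1=O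
F7 | step 3 | (3S)-3-{4-[(tert-butyldimethylsilyl)oxy]-3-methoxyphenyl}-5-(trimethylsilyl)pent-4-ynoic acid | C[Si](C)(C)C#C[C@H](c1ccc(O[Si](C)(C)C(C)(C)C)c(OC)c1)CC(=O)O
F8 | step 3 | (4S)-4-benzyl-3-[(3S)-3-{4-[(tert-butyldimethylsilyl)oxy]-3-methoxyphenyl}-5-(trimethylsilyl)pent-4-ynoyl]-1,3-oxazolidin-2-one | C[Si](C)(C)C#C[C@H](c1ccc(O[Si](C)(C)C(C)(C)C)c(OC)c1)CC(=O)N1[C@@H](Cc2ccccc2)COC1=O
F9 | step 3 | (4S)-4-benzyl-3-[(2S,3S)-3-{4-[(tert-butyldimethylsilyl)oxy]-3-methoxyphenyl}-2-(prop-2-en-1-yl)-5-(trimethylsilyl)pent-4-ynoyl]-1,3-oxazolidin-2-one | C[Si](C)(C)C#C[C@H](c1ccc(O[Si](C)(C)C(C)(C)C)c(OC)c1)[C@H](CC=C)C(=O)N1[C@@H](Cc2ccccc2)COC1=O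
F10 | step 3 | (2S,3S)-3-{4-[(tert-butyldimethylsilyl)oxy]-3-methoxyphenyl}-2-(prop-2-en-1-yl)-5-(trimethylsilyl)pent-4-yn-1-ol | C[Si](C)(C)C#C[C@H](c1ccc(O[Si](C)(C)C(C)(C)C)c(OC)c1)[C@H](CC=C)CO
F11 | step 3 | (2S,3R)-3-{4-[(tert-butyldimethylsilyl)oxy]-3-methoxyphenyl}-2-(prop-2-en-1-yl)pent-4-yn-1-ol | C#C[C@H](c1ccc(O[Si](C)(C)C(C)(C)C)c(OC)c1)[C@H](CC=C)CO
F12 | step 10 | trimethylsilyl enol ether of 9 (E/Z mixture at the enol double bond) | C[Si](C)(C)OC=C[C@H](C(OC)OC)[C@H](C#C)c1ccc(O[Si](C)(C)C(C)(C)C)c(OC)c1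
F13 | step 10 | β-hydroxy aldehyde from F12 and 15 (mixture at the two new centres) | O=CC(C(O)C1=CC(OC)=C(OC(=O)C(C)(C)C)C(=O)O1)[C@H](C(OC)OC)[C@H](C#C)c1ccc(O[Si](C)(C)C(C)(C)C)c(OC)c1
F14 | step 10 | methanesulfonate of F13 | O=CC(C(OS(C)(=O)=O)C1=CC(OC)=C(OC(=O)C(C)(C)C)C(=O)O1)[C@H](C(OC)OC)[C@H](C#C)c1ccc(O[Si](C)(C)C(C)(C)C)c(OC)c1
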